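**Plan**

1. Retrosynthetic cuts: the C1–CH3 bond of the bromohydrin ring (methyl addition to an α-bromo ketone); the side-chain C(OH)–CH= bond (asymmetric alkenylzinc addition to a methyl ketone); ring bonds C2–C3 and C4–C5 of the bromohydrin ring ([4+2]); the CMe2–CH bond of the bromo-methylidene ring (epoxy-olefin cyclisation of geranyl acetate).
2. Forward order: the bromo-methylidene ring is made first (steps 1–8, ending as alkyne 9); the bromohydrin ring is closed last (step 10) from a C4 bromo-silyloxy-diene and methyl vinyl ketone; then fragment union (11), unmasking (12) and methylation (13).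
3. Enabling feature: in the bromohydrin ring (cyclohexanol numbering: C1 carbinol, C2 CHBr, C4 CH–side chain) oxygen sits at C1, bromine at C2, and the side chain at C4 is 1,4 to O and cis-1,3 to Br. This is the imprint of an endo Diels–Alder adduct of a (Z)-1-bromo-2-silyloxybuta-1,3-diene (gives C2, C1, C6, C5) with a vinyl ketone (gives C3, C4; its carbonyl becomes the side-chain carbinol carbon).
4. Helper: the TIPS enol ether activates the diene and directs regiochemistry, then masks the C1 ketone during fragment union; it is removed in step 12.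
5. Stereochemistry: the first ring from Shi epoxidation and chair cyclisation, with Br installed by inversion of the epimerised carbinol; C4 of the bromohydrin ring from the Diels–Alder catalyst, C2 relayed in the same event (endo rule, Z-diene), C1 by substrate-controlled equatorial methyl addition; the side-chain carbinol from ligand-controlled vinylation.

Key step: step 10

Remark: the target is read as (1R,2S,4S)-2-bromo-4-[(2S,3E)-4-[(1R,3S)-3-bromo-2,2-dimethyl-6-methylidenecyclohexyl]-2-hydroxybut-3-en-2-yl]-1-methylcyclohexan-1-ol (Br, OH and side chain all cis on the bromohydrin ring; Br and side chain cis on the other ring); for each chiral catalyst the antipode that gives the stated configuration is meant, both antipodes being accessible.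

**Route**

Step 1
Reactants: 1 geranyl acetate
Product: 2 (2E)-5-[(2S)-3,3-dimethyloxiran-2-yl]-3-methylpent-2-en-1-yl acetate
Conditions: L-fructose-derived Shi ketone (30 mol %), Oxone, K2CO3, Bu4NHSO4, MeCN/DMM/aq. borate buffer (pH 10.5), 0 °C
Reagents that add atoms: Oxone (potassium peroxymonosulfate), [K+].[O-]S(=O)(=O)OO
Why: Shi epoxidation (dioxirane, spiro transition state) should take the electron-richer distal trisubstituted alkene in preference to the one deactivated by the allylic acetate, and the ketone antipode is chosen to give the (S)-epoxide.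

Step 2
Reactants: 2 (2E)-5-[(2S)-3,3-dimethyloxiran-2-yl]-3-methylpent-2-en-1-yl acetate
Product: 3 [(1R,3S)-3-hydroxy-2,2-dimethyl-6-methylidenecyclohexyl]methyl acetate
Conditions: ZrCl4 (1.1 equiv), CH2Cl2, 0 → 23 °C
Reagents that add atoms: none
Why: Lewis-acid epoxy-olefin (cation–olefin) cyclisation through a chair, in which the alkene attacks the tertiary epoxide carbon with inversion, the carbinol keeps the epoxide configuration, the E-alkene places CH2OAc equatorial (cis to OH) and proton loss from the methyl group gives the exocyclic alkene.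

Step 3
Reactants: 3 [(1R,3S)-3-hydroxy-2,2-dimethyl-6-methylidenecyclohexyl]methyl acetate
Product: 4 [(1R)-2,2-dimethyl-6-methylidene-3-oxocyclohexyl]methyl acetate
Conditions: Dess–Martin periodinane, NaHCO3, CH2Cl2, 23 °C
Reagents that add atoms: none
Why: Dess–Martin oxidation of the secondary alcohol; the remaining stereocentre is not α to the new ketone and cannot epimerise.

Step 4
Reactants: 4 [(1R)-2,2-dimethyl-6-methylidene-3-oxocyclohexyl]methyl acetate
Product: 5 [(1R,3R)-3-hydroxy-2,2-dimethyl-6-methylidenecyclohexyl]methyl acetate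
Conditions: L-Selectride, THF, −78 °C
Reagents that add atoms: none
Why: The bulky trialkylborohydride should attack from the equatorial direction and give the axial alcohol (trans to CH2OAc), the epimer needed for inversion in step 5; the acetate should survive at −78 °C.

Step 5
Reactants: 5 [(1R,3R)-3-hydroxy-2,2-dimethyl-6-methylidenecyclohexyl]methyl acetate
Product: 6 [(1R,3S)-3-bromo-2,2-dimethyl-6-methylidenecyclohexyl]methyl acetate
Conditions: CBr4, PPh3, CH2Cl2, 0 → 23 °C
Reagents that add atoms: carbon tetrabromide, BrC(Br)(Br)Br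
Why: Appel reaction, in which bromide displaces the axial alkoxyphosphonium group with inversion to give the equatorial bromide cis to CH2OAc.

Step 6
Reactants: 6 [(1R,3S)-3-bromo-2,2-dimethyl-6-methylidenecyclohexyl]methyl acetate
Product: 7 [(1R,3S)-3-bromo-2,2-dimethyl-6-methylidenecyclohexyl]methanol
Conditions: K2CO3, MeOH, 0 → 23 °C
Reagents that add atoms: none
Why: Carbonate-catalysed methanolysis of the acetate; the hindered equatorial secondary bromide and the exocyclic alkene should be inert.

Step 7
Reactants: 7 [(1R,3S)-3-bromo-2,2-dimethyl-6-methylidenecyclohexyl]methanol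
Product: 8 (1R,3S)-3-bromo-2,2-dimethyl-6-methylidenecyclohexane-1-carbaldehyde
Conditions: Dess–Martin periodinane, NaHCO3, CH2Cl2, 0 °C
Reagents that add atoms: none
Why: Buffered Dess–Martin oxidation gives the aldehyde under non-basic conditions, so the α-stereocentre and the β,γ-alkene should not isomerise.

Step 8
Reactants: 8 (1R,3S)-3-bromo-2,2-dimethyl-6-methylidenecyclohexane-1-carbaldehyde
Product: 9 (1S,3S)-1-bromo-3-ethynyl-2,2-dimethyl-4-methylidenecyclohexane
Conditions: TMSCHN2, LDA, THF, −78 °C; then 8, −78 → 0 °C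
Reagents that add atoms: (trimethylsilyl)diazomethane, C[Si](C)(C)C=[N+]=[N-]
Why: Colvin homologation (addition of lithiated TMS-diazomethane, Peterson elimination, N2 loss and 1,2-H shift of the alkylidene carbene) gives the terminal alkyne at low temperature, chosen to avoid base-mediated isomerisation of the aldehyde.

Step 9
Reactants: 10 2-(trimethylsilyloxy)buta-1,3-diene
Product: 12 {[(1Z)-1-bromobuta-1,3-dien-2-yl]oxy}tri(propan-2-yl)silane, via 1-bromobut-3-en-2-one 11 (not isolated)
Conditions: NBS, CH2Cl2, −40 °C; then TIPSOTf, iPr2NEt, −78 → 0 °C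
Reagents that add atoms: N-bromosuccinimide, O=C1CCC(=O)N1Br; triisopropylsilyl trifluoromethanesulfonate, CC(C)[Si](OS(=O)(=O)C(F)(F)F)(C(C)C)C(C)C
Why: Electrophilic bromination of the silyl dienol ether at its oxygen-bearing terminus gives the bromomethyl vinyl ketone, and soft enolisation (silyl triflate, hindered amine) should give the Z bromo enol silane (Br syn to O, anti to the vinyl group).

Step 10
Reactants: 12 {[(1Z)-1-bromobuta-1,3-dien-2-yl]oxy}tri(propan-2-yl)silane; 13 but-3-en-2-one (methyl vinyl ketone)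
Product: 14 1-[(1S,5S)-5-bromo-4-{[tri(propan-2-yl)silyl]oxy}cyclohex-3-en-1-yl]ethan-1-one
Conditions: (S)-o-tolyl-CBS oxazaborolidine·Tf2NH (20 mol %), CH2Cl2, −78 → −40 °C; Et3N quench
Reagents that add atoms: none
Why: Asynchronous concerted [4+2] cycloaddition of normal electron demand: the cationic oxazaborolidine lowers the enone LUMO, the bromine-bearing enol-ether terminus bonds to the enone β-carbon and the vinyl terminus closes on the α-carbon, so the six-membered ring forms through two C–C bonds, with the silyloxy group (para director) placing the masked ketone 1,4 to the acetyl-bearing carbon and the C–Br carbon beside it. The closest known reaction type is the oxazaborolidinium-catalysed Diels–Alder reaction of 2-silyloxybuta-1,3-dienes with acrylates and enones; only the bromine on the diene terminus is new. The acetyl-bearing stereocentre is set by the catalyst, which shields one face of the bound enone so that the diene adds to the α-Si face. The C–Br stereocentre is set relative to it by the endo rule together with the Z geometry of the bromo enol ether (Br "outside"), which makes Br and acetyl cis. The step needs para regioselectivity, endo selectivity and π-facial selectivity, secured by the strong donor at C2 of the diene, by Lewis-acid catalysis at low temperature and by the catalyst; the E-diene (Br "inside") should be too slow to compete. The enol ether of the adduct keeps the new ketone masked and regiodefined, so the bromomethine cannot epimerise before step 12.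

Step 11
Reactants: 9 (1S,3S)-1-bromo-3-ethynyl-2,2-dimethyl-4-methylidenecyclohexane; 14 1-[(1S,5S)-5-bromo-4-{[tri(propan-2-yl)silyl]oxy}cyclohex-3-en-1-yl]ethan-1-one
Product: 17 (2S,3E)-4-[(1R,3S)-3-bromo-2,2-dimethyl-6-methylidenecyclohexyl]-2-[(1S,5S)-5-bromo-4-{[tri(propan-2-yl)silyl]oxy}cyclohex-3-en-1-yl]but-3-en-2-ol, via alkenylzirconocene chloride 15 (not isolated), via alkenyl(methyl)zinc 16 (not isolated)
Conditions: 9, Cp2Zr(H)Cl, CH2Cl2, 23 °C; Me2Zn, toluene, −78 °C; then 14, Ti(OiPr)4 (1.2 equiv), trans-1,2-bis(hydroxycamphorsulfonamido)cyclohexane ligand (10 mol %), toluene, 23 °C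
Reagents that add atoms: none
Why: Syn-hydrozirconation of the terminal alkyne (faster than the 1,1-disubstituted alkene), Zr-to-Zn transmetalation and titanium/bis(sulfonamide)-catalysed asymmetric addition of the E-alkenylzinc to the methyl ketone, in which the ligand distinguishes methyl from the branched ring substituent and should direct Re-face attack to the (S)-carbinol, while the enol silane keeps the ring ketone masked.

Step 12
Reactants: 17 (2S,3E)-4-[(1R,3S)-3-bromo-2,2-dimethyl-6-methylidenecyclohexyl]-2-[(1S,5S)-5-bromo-4-{[tri(propan-2-yl)silyl]oxy}cyclohex-3-en-1-yl]but-3-en-2-ol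
Product: 18 (2S,4S)-2-bromo-4-[(2S,3E)-4-[(1R,3S)-3-bromo-2,2-dimethyl-6-methylidenecyclohexyl]-2-hydroxybut-3-en-2-yl]cyclohexan-1-one
Conditions: HF·pyridine, pyridine, THF, 0 °C
Reagents that add atoms: none
Why: Protodesilylation of the TIPS enol ether protonates the unsubstituted enol carbon, so the bromomethine is untouched and Br stays equatorial and cis to the side chain; buffered acidic conditions avoid an α'-enolate (Favorskii) and spare the tertiary allylic alcohol.

Step 13
Reactants: 18 (2S,4S)-2-bromo-4-[(2S,3E)-4-[(1R,3S)-3-bromo-2,2-dimethyl-6-methylidenecyclohexyl]-2-hydroxybut-3-en-2-yl]cyclohexan-1-one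
Product: 19 (1R,2S,4S)-2-bromo-4-[(2S,3E)-4-[(1R,3S)-3-bromo-2,2-dimethyl-6-methylidenecyclohexyl]-2-hydroxybut-3-en-2-yl]-1-methylcyclohexan-1-ol (target)
Conditions: MeTi(OiPr)3 (3 equiv), Et2O/THF, −40 → 0 °C
Reagents that add atoms: methyltitanium triisopropoxide, C[Ti](OC(C)C)(OC(C)C)OC(C)C
Why: 1,2-Addition of a bulky, non-basic methyltitanium reagent to the α-bromo ketone in a ring locked by the equatorial side chain should occur from the equatorial direction, giving the axial tertiary alcohol cis to bromine (syn-bromohydrin, as in Grignard additions to α-halocyclohexanones) without enolisation or epimerisation of the bromomethine.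

**Compound list**

1 | geranyl acetate, (2E)-3,7-dimethylocta-2,6-dien-1-yl acetate | CC(=O)OC/C=C(\C)CCC=C(C)C | starting material
2 | (2E)-5-[(2S)-3,3-dimethyloxiran-2-yl]-3-methylpent-2-en-1-yl acetate | CC(=O)OC/C=C(\C)CC[C@@H]1OC1(C)C | intermediate
3 | [(1R,3S)-3-hydroxy-2,2-dimethyl-6-methylidenecyclohexyl]methyl acetate | C=C1CC[C@H](O)C(C)(C)[C@@H]1COC(C)=O | intermediate
4 | [(1R)-2,2-dimethyl-6-methylidene-3-oxocyclohexyl]methyl acetate | C=C1CCC(=O)C(C)(C)[C@@H]1COC(C)=O | intermediate
5 | [(1R,3R)-3-hydroxy-2,2-dimethyl-6-methylidenecyclohexyl]methyl acetate | C=C1CC[C@@H](O)C(C)(C)[C@@H]1COC(C)=O | intermediate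
6 | [(1R,3S)-3-bromo-2,2-dimethyl-6-methylidenecyclohexyl]methyl acetate | C=C1CC[C@H](Br)C(C)(C)[C@@H]1COC(C)=O | intermediate
7 | [(1R,3S)-3-bromo-2,2-dimethyl-6-methylidenecyclohexyl]methanol | C=C1CC[C@H](Br)C(C)(C)[C@@H]1CO | intermediate
8 | (1R,3S)-3-bromo-2,2-dimethyl-6-methylidenecyclohexane-1-carbaldehyde | C=C1CC[C@H](Br)C(C)(C)[C@@H]1C=O | intermediate
9 | (1S,3S)-1-bromo-3-ethynyl-2,2-dimethyl-4-methylidenecyclohexane | C=C1CC[C@H](Br)C(C)(C)[C@@H]1C#C | intermediate
10 | 2-(trimethylsilyloxy)buta-1,3-diene | C=CC(=C)O[Si](C)(C)C | starting material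
11 | 1-bromobut-3-en-2-one | BrCC(=O)C=C | intermediate
12 | {[(1Z)-1-bromobuta-1,3-dien-2-yl]oxy}tri(propan-2-yl)silane | Br/C=C(\O[Si](C(C)C)(C(C)C)C(C)C)C=C | intermediate
13 | but-3-en-2-one (methyl vinyl ketone) | CC(=O)C=C | starting material
14 | 1-[(1S,5S)-5-bromo-4-{[tri(propan-2-yl)silyl]oxy}cyclohex-3-en-1-yl]ethan-1-one | CC(=O)[C@H]1CC=C(O[Si](C(C)C)(C(C)C)C(C)C)[C@@H](Br)C1 | intermediate
15 | chloridobis(cyclopentadienyl){(E)-2-[(1R,3S)-3-bromo-2,2-dimethyl-6-methylidenecyclohexyl]ethenyl}zirconium | C=C1CC[C@H](Br)C(C)(C)[C@@H]1/C=C/[Zr](Cl)(C1C=CC=C1)C1C=CC=C1 | intermediate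
16 | {(E)-2-[(1R,3S)-3-bromo-2,2-dimethyl-6-methylidenecyclohexyl]ethenyl}(methyl)zinc | C=C1CC[C@H](Br)C(C)(C)[C@@H]1/C=C/[Zn]C | intermediate
17 | (2S,3E)-4-[(1R,3S)-3-bromo-2,2-dimethyl-6-methylidenecyclohexyl]-2-[(1S,5S)-5-bromo-4-{[tri(propan-2-yl)silyl]oxy}cyclohex-3-en-1-yl]but-3-en-2-ol | C=C1CC[C@H](Br)C(C)(C)[C@@H]1/C=C/[C@@](C)(O)[C@H]1CC=C(O[Si](C(C)C)(C(C)C)C(C)C)[C@@H](Br)C1 | intermediate
18 | (2S,4S)-2-bromo-4-[(2S,3E)-4-[(1R,3S)-3-bromo-2,2-dimethyl-6-methylidenecyclohexyl]-2-hydroxybut-3-en-2-yl]cyclohexan-1-one | C=C1CC[C@H](Br)C(C)(C)[C@@H]1/C=C/[C@@](C)(O)[C@H]1CCC(=O)[C@@H](Br)C1 | intermediate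
19 | (1R,2S,4S)-2-bromo-4-[(2S,3E)-4-[(1R,3S)-3-bromo-2,2-dimethyl-6-methylidenecyclohexyl]-2-hydroxybut-3-en-2-yl]-1-methylcyclohexan-1-ol | C=C1CC[C@H](Br)C(C)(C)[C@@H]1/C=C/[C@@](C)(O)[C@H]1CC[C@@](C)(O)[C@@H](Br)C1 | target

**Step count and risks**

Total steps: 13. Longest linear sequence: 11 steps (1–8, then 11–13).

Three steps most likely to fail:

1. Step 10 (Diels–Alder). The bromodiene may add with poor endo/exo or facial discrimination, or the Lewis acid may ionise the allylic C–Br bond of the adduct (2-silyloxyallyl cation) and scramble the bromomethine. Fallback, from 12 and back at 14: change from Lewis-acid to iminium-ion activation. Diene 12 and acrolein, with a 5-benzyl-2-tert-butyl-3-methylimidazolidin-4-one trifluoroacetate organocatalyst (20 mol %, MeCN/H2O, −20 °C), should give the endo aldehyde (1S,5S)-5-bromo-4-{[tri(propan-2-yl)silyl]oxy}cyclohex-3-ene-1-carbaldehyde F1. Addition of MeMgBr (THF, −78 °C) gives 1-[(1S,5S)-5-bromo-4-{[tri(propan-2-yl)silyl]oxy}cyclohex-3-en-1-yl]ethan-1-ol F2 as a carbinol mixture, and Dess–Martin oxidation returns to 14.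

2. Step 11 (asymmetric vinylation). Facial control at the ketone may be weak or mismatched with the neighbouring ring stereocentre, or the alkenylzinc may be lost by protonolysis before it adds. Fallback, from 14 and 8 and back at 17: move the stereo-defining bond from the alkenyl–carbinol bond to the methyl–carbinol bond. The lithium enolate of 14 (LDA, THF, −78 °C) adds to aldehyde 8 to give 3-[(1R,3S)-3-bromo-2,2-dimethyl-6-methylidenecyclohexyl]-1-[(1S,5S)-5-bromo-4-{[tri(propan-2-yl)silyl]oxy}cyclohex-3-en-1-yl]-3-hydroxypropan-1-one F3. Mesylation with in situ elimination (MsCl, Et3N, 0 °C) gives the enone (2E)-3-[(1R,3S)-3-bromo-2,2-dimethyl-6-methylidenecyclohexyl]-1-[(1S,5S)-5-bromo-4-{[tri(propan-2-yl)silyl]oxy}cyclohex-3-en-1-yl]prop-2-en-1-one F4. Catalytic asymmetric methyl transfer (Me2Zn, Ti(OiPr)4, the same bis(sulfonamide) ligand family) then gives 17.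

3. Step 5 (Appel bromination). E2 elimination or a 1,2-methyl shift from the activated axial neopentyl-type carbinol may outrun SN2 displacement. Fallback, from 1 and back at 6: install the C–Br bond before ring closure and let a bromonium ion start the cyclisation. Shi epoxidation of 1 with the D-fructose-derived ketone gives (2E)-5-[(2R)-3,3-dimethyloxiran-2-yl]-3-methylpent-2-en-1-yl acetate F5. Opening at the secondary carbon with inversion (Li2NiBr4, THF) gives (2E,6S)-6-bromo-7-hydroxy-3,7-dimethyloct-2-en-1-yl acetate F6. Ionisation of the tertiary carbinol with bromine participation (BF3·OEt2, HFIP/CH2Cl2, −20 °C) and chair cyclisation should give 6 directly with equatorial bromine.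

**Further compounds**

F1 | step 10 | (1S,5S)-5-bromo-4-{[tri(propan-2-yl)silyl]oxy}cyclohex-3-ene-1-carbaldehyde | O=C[C@H]1CC=C(O[Si](C(C)C)(C(C)C)C(C)C)[C@@H](Br)C1
F2 | step 10 | 1-[(1S,5S)-5-bromo-4-{[tri(propan-2-yl)silyl]oxy}cyclohex-3-en-1-yl]ethan-1-ol | CC(O)[C@H]1CC=C(O[Si](C(C)C)(C(C)C)C(C)C)[C@@H](Br)C1
F3 | step 11 | 3-[(1R,3S)-3-bromo-2,2-dimethyl-6-methylidenecyclohexyl]-1-[(1S,5S)-5-bromo-4-{[tri(propan-2-yl)silyl]oxy}cyclohex-3-en-1-yl]-3-hydroxypropan-1-one | C=C1CC[C@H](Br)C(C)(C)[C@@H]1C(O)CC(=O)[C@H]1CC=C(O[Si](C(C)C)(C(C)C)C(C)C)[C@@H](Br)C1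
F4 | step 11 | (2E)-3-[(1R,3S)-3-bromo-2,2-dimethyl-6-methylidenecyclohexyl]-1-[(1S,5S)-5-bromo-4-{[tri(propan-2-yl)silyl]oxy}cyclohex-3-en-1-yl]prop-2-en-1-one | C=C1CC[C@H](Br)C(C)(C)[C@@H]1/C=C/C(=O)[C@H]1CC=C(O[Si](C(C)C)(C(C)C)C(C)C)[C@@H](Br)C1
F5 | step 5 | (2E)-5-[(2R)-3,3-dimethyloxiran-2-yl]-3-methylpent-2-en-1-yl acetate | CC(=O)OC/C=C(\C)CC[C@H]1OC1(C)C
F6 | step 5 | (2E,6S)-6-bromo-7-hydroxy-3,7-dimethyloct-2-en-1-yl acetate | CC(=O)OC/C=C(\C)CC[C@H](Br)C(C)(C)O
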